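**Plan**
- Retrosynthetic cuts: the C6–CO bond and the CO–aryl bond of the diketone (both to an oxalic bis(N-methoxy-N-methylamide) linchpin), the C8–prenyl bond, the C3=C4 alkene (to a 4-methoxychromane), and last the pyran bonds C3–C4 and O1–C2.
- Enabling feature: pyran C4 is a benzylic carbon on C4a, and C4a lies between the oxygen-bearing ring carbons C5 and C8a, so C4 and O1 are the two ends of an ortho-quinone methide of a 2,6-dioxygenated 4-methoxybenzaldehyde.
- Forward: the benzene ring is bought as 5-methoxyresorcinol, formylated between its hydroxyls and monosilylated. The pyran ring is then closed with 2-methylpropene and methanol is eliminated to give the chromene.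
- The side chains follow: prenyl at C8 by lithiation steered by the silyl ether, then, after silyl-to-MOM exchange, the aryl diketone at C6 by lithiation and two successive ketone syntheses on the oxalamide; acid deprotection ends the route.
- Stereochemistry: the target has no stereocentre; C4 of the chromane and the acetal carbon of the tetrahydropyranyl group are racemic and both are removed.

Key step: step 5

Remark: Grignard reagent 18 is taken as the commercial THF solution of the racemic tetrahydropyranyl ether, and the target is drawn in its open, hydrogen-bonded 2-hydroxybenzil form.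

**Step 1**
Reactants: 1 5-methoxyresorcinol
Product: 2 1-methoxy-3,5-bis(methoxymethoxy)benzene
Conditions: NaH, MOMCl, DMF, 0 °C → rt
Reagents that add atoms: chloromethyl methyl ether, COCCl
Why: Williamson-type O-alkylation of both phenoxides by the reactive α-chloro ether should give the bis-MOM ether, whose acetal oxygens later direct the lithiation.

**Step 2**
Reactants: 2 1-methoxy-3,5-bis(methoxymethoxy)benzene
Product: 4 4-methoxy-2,6-bis(methoxymethoxy)benzaldehyde, via aryllithium 3 (not isolated)
Conditions: n-BuLi, TMEDA, THF, 0 °C; DMF, 0 °C → rt; H2O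
Reagents that add atoms: N,N-dimethylformamide, CN(C)C=O
Why: Directed ortho-metalation should occur at the carbon between the two cooperatively chelating MOM-oxy groups, and formylation of the aryllithium with DMF (Bouveault aldehyde synthesis) places the aldehyde para to the methoxy group.

**Step 3**
Reactants: 4 4-methoxy-2,6-bis(methoxymethoxy)benzaldehyde
Product: 5 2,6-dihydroxy-4-methoxybenzaldehyde
Conditions: HCl (cat.), MeOH, 50 °C; aqueous work-up
Reagents that add atoms: none
Why: Acid-catalysed acetal exchange with methanol should cleave both MOM ethers, helped by the ortho carbonyl group, and release the symmetric dihydroxy aldehyde.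

**Step 4**
Reactants: 5 2,6-dihydroxy-4-methoxybenzaldehyde
Product: 6 2-hydroxy-4-methoxy-6-(triisopropylsilyloxy)benzaldehyde
Conditions: TIPSCl (1.05 equiv), imidazole, CH2Cl2, 0 °C
Reagents that add atoms: triisopropylsilyl chloride, CC(C)[Si](Cl)(C(C)C)C(C)C
Why: Silyl ether formation on one of two equivalent phenols should stop after the first silylation, because the remaining hydroxyl is then locked in a hydrogen bond to the aldehyde and is much less nucleophilic.

**Step 5**
Reactants: 6 2-hydroxy-4-methoxy-6-(triisopropylsilyloxy)benzaldehyde; 7 2-methylpropene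
Product: 10 rac-4,7-dimethoxy-2,2-dimethyl-5-(triisopropylsilyloxy)chromane, via dimethyl acetal 8 (not isolated), via ortho-quinone methide 9 (not isolated)
Conditions: 7 (excess, condensed), HC(OMe)3 (2 equiv), Sc(OTf)3 (10 mol%), CH2Cl2, sealed tube, 0 °C → rt
Reagents that add atoms: trimethyl orthoformate, COC(OC)OC
Why: Sc(OTf)3 and trimethyl orthoformate should convert the aldehyde into dimethyl acetal 8, which ionises with the push of the free ortho hydroxyl to a methoxy-substituted oxocarbenium ion, the O-protonated form of ortho-quinone methide 9. 2-Methylpropene then adds across the O=C–C=CH(OMe) heterodiene in an inverse-electron-demand hetero-Diels–Alder reaction, or in its stepwise limit by cation–olefin addition and capture of the tertiary cation by the phenol oxygen, forming C3–C4 and O1–C2. The closest known reaction type is the Lewis-acid-catalysed three-component coupling of salicylaldehydes, orthoformates and alkenes to 4-alkoxychromanes. The pyran ring is closed intermolecularly as a [4+2] annulation in which four ring atoms come from the quinone methide and two from the alkene. The new stereocentre at C4 is formed as a racemate without control, which is harmless because step 6 removes it. The selectivity needed is the orientation of the alkene, secured by Markovnikov polarity (CH2 to the benzylic carbon, tertiary carbon to oxygen), while the silyl ether leaves only one phenol to close the ring, blocks a second annulation at C4 and, together with excess alkene, holds back self-condensation of the electron-rich ring.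

**Step 6**
Reactants: 10 rac-4,7-dimethoxy-2,2-dimethyl-5-(triisopropylsilyloxy)chromane
Product: 11 7-methoxy-2,2-dimethyl-5-(triisopropylsilyloxy)-2H-chromene
Conditions: PPTS (10 mol%), toluene, 110 °C, 4 Å MS
Reagents that add atoms: none
Why: Acid-catalysed E1 elimination of methanol should proceed through a C4 benzylic cation stabilised by the C5, C7 and ring oxygens, and loss of a C3 proton gives the conjugated chromene and erases the C4 stereocentre.

**Step 7**
Reactants: 11 7-methoxy-2,2-dimethyl-5-(triisopropylsilyloxy)-2H-chromene; 12 1-bromo-3-methylbut-2-ene (prenyl bromide)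
Product: 14 7-methoxy-2,2-dimethyl-8-(3-methylbut-2-enyl)-5-(triisopropylsilyloxy)-2H-chromene, via 8-lithiochromene 13 (not isolated)
Conditions: n-BuLi, TMEDA, THF, 0 °C; CuBr·SMe2 (10 mol%), 12, −78 °C → rt
Reagents that add atoms: none
Why: Directed ortho-metalation should take place at C8, which lies between the methoxy group and the pyran oxygen, because C6 is shielded by the bulky, weakly coordinating silyl ether, and copper-catalysed allylic substitution then joins the aryl carbon to the primary carbon of prenyl bromide.

**Step 8**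
Reactants: 14 7-methoxy-2,2-dimethyl-8-(3-methylbut-2-enyl)-5-(triisopropylsilyloxy)-2H-chromene
Product: 15 7-methoxy-2,2-dimethyl-8-(3-methylbut-2-enyl)-2H-chromen-5-ol
Conditions: Bu4NF, THF, 0 °C; H2O
Reagents that add atoms: none
Why: Fluoride-induced cleavage of the aryl silyl ether, driven by Si–F bond formation, should free the C5 phenol without touching either alkene.

**Step 9**
Reactants: 15 7-methoxy-2,2-dimethyl-8-(3-methylbut-2-enyl)-2H-chromen-5-ol
Product: 16 7-methoxy-5-(methoxymethoxy)-2,2-dimethyl-8-(3-methylbut-2-enyl)-2H-chromene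
Conditions: NaH, MOMCl, DMF, 0 °C
Reagents that add atoms: chloromethyl methyl ether, COCCl
Why: Williamson-type O-alkylation of the phenoxide installs a MOM ether, which is a strong directing group for the second metalation.

**Step 10**
Reactants: 16 7-methoxy-5-(methoxymethoxy)-2,2-dimethyl-8-(3-methylbut-2-enyl)-2H-chromene; 17 N,N'-dimethoxy-N,N'-dimethyloxamide; 18 4-(tetrahydro-2H-pyran-2-yloxy)phenylmagnesium bromide
Product: 21 1-[7-methoxy-5-(methoxymethoxy)-2,2-dimethyl-8-(3-methylbut-2-enyl)-2H-chromen-6-yl]-2-[4-(tetrahydro-2H-pyran-2-yloxy)phenyl]ethane-1,2-dione, via 6-lithiochromene 19 (not isolated), via lithium hemiaminal alkoxide 20 (not isolated)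
Conditions: n-BuLi, TMEDA, THF, −20 → 0 °C; added to 17 (1.1 equiv), THF, −78 °C; 18 (0.5 M in THF, 3 equiv), −78 → 0 °C; H2O
Reagents that add atoms: none
Why: Directed ortho-metalation at C6, the only remaining aryl C–H and flanked by the MOM-oxy and methoxy groups, is followed by two successive Weinreb ketone syntheses on the oxalamide, in which the chelated tetrahedral adduct 20 masks the first carbonyl while the aryl Grignard reagent adds to the second amide, so that aqueous work-up should release the unsymmetrical 1,2-diketone.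

**Step 11**
Reactants: 21 1-[7-methoxy-5-(methoxymethoxy)-2,2-dimethyl-8-(3-methylbut-2-enyl)-2H-chromen-6-yl]-2-[4-(tetrahydro-2H-pyran-2-yloxy)phenyl]ethane-1,2-dione
Product: 22 1-[5-hydroxy-7-methoxy-2,2-dimethyl-8-(3-methylbut-2-enyl)-2H-chromen-6-yl]-2-(4-hydroxyphenyl)ethane-1,2-dione (CNP0184805.0)
Conditions: HCl (3 M aq, cat.), MeOH, rt → 40 °C
Reagents that add atoms: none
Why: Acid-catalysed transacetalisation in methanol should remove the MOM ether, assisted by the ortho carbonyl, and the tetrahydropyranyl ether, while the prenyl group has no ortho hydroxyl to cyclise onto and the chromene tolerates dilute acid.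

**Compound list**
1 | 5-methoxyresorcinol | COc1cc(O)cc(O)c1 | starting material
2 | 1-methoxy-3,5-bis(methoxymethoxy)benzene | COCOc1cc(OC)cc(OCOC)c1 | intermediate
3 | 4-methoxy-2,6-bis(methoxymethoxy)phenyllithium | [Li]c1c(OCOC)cc(OC)cc1OCOC | intermediate (not isolated)
4 | 4-methoxy-2,6-bis(methoxymethoxy)benzaldehyde | COCOc1cc(OC)cc(OCOC)c1C=O | intermediate
5 | 2,6-dihydroxy-4-methoxybenzaldehyde | COc1cc(O)c(C=O)c(O)c1 | intermediate
6 | 2-hydroxy-4-methoxy-6-(triisopropylsilyloxy)benzaldehyde | COc1cc(O)c(C=O)c(O[Si](C(C)C)(C(C)C)C(C)C)c1 | intermediate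
7 | 2-methylpropene | CC(C)=C | starting material
8 | 2-(dimethoxymethyl)-5-methoxy-3-(triisopropylsilyloxy)phenol | COc1cc(O)c(C(OC)OC)c(O[Si](C(C)C)(C(C)C)C(C)C)c1 | intermediate (not isolated)
9 | 3-methoxy-6-(methoxymethylidene)-5-(triisopropylsilyloxy)cyclohexa-2,4-dien-1-one, reacting as its O-protonated form | COC=C1C(=O)C=C(OC)C=C1O[Si](C(C)C)(C(C)C)C(C)C | intermediate (not isolated)
10 | rac-4,7-dimethoxy-2,2-dimethyl-5-(triisopropylsilyloxy)chromane (racemic at C4) | COC1CC(C)(C)Oc2cc(OC)cc(O[Si](C(C)C)(C(C)C)C(C)C)c12 | intermediate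
11 | 7-methoxy-2,2-dimethyl-5-(triisopropylsilyloxy)-2H-chromene | COc1cc(O[Si](C(C)C)(C(C)C)C(C)C)c2C=CC(C)(C)Oc2c1 | intermediate
12 | 1-bromo-3-methylbut-2-ene (prenyl bromide) | CC(C)=CCBr | starting material
13 | 7-methoxy-2,2-dimethyl-5-(triisopropylsilyloxy)-2H-chromen-8-yllithium | [Li]c1c(OC)cc(O[Si](C(C)C)(C(C)C)C(C)C)c2C=CC(C)(C)Oc12 | intermediate (not isolated)
14 | 7-methoxy-2,2-dimethyl-8-(3-methylbut-2-enyl)-5-(triisopropylsilyloxy)-2H-chromene | COc1cc(O[Si](C(C)C)(C(C)C)C(C)C)c2C=CC(C)(C)Oc2c1CC=C(C)C | intermediate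
15 | 7-methoxy-2,2-dimethyl-8-(3-methylbut-2-enyl)-2H-chromen-5-ol | COc1cc(O)c2C=CC(C)(C)Oc2c1CC=C(C)C | intermediate
16 | 7-methoxy-5-(methoxymethoxy)-2,2-dimethyl-8-(3-methylbut-2-enyl)-2H-chromene | COCOc1cc(OC)c(CC=C(C)C)c2OC(C)(C)C=Cc12 | intermediate
17 | N,N'-dimethoxy-N,N'-dimethyloxamide | CON(C)C(=O)C(=O)N(C)OC | starting material
18 | 4-(tetrahydro-2H-pyran-2-yloxy)phenylmagnesium bromide (racemic) | Br[Mg]c1ccc(OC2CCCCO2)cc1 | starting material
19 | 7-methoxy-5-(methoxymethoxy)-2,2-dimethyl-8-(3-methylbut-2-enyl)-2H-chromen-6-yllithium | [Li]c1c(OCOC)c2C=CC(C)(C)Oc2c(CC=C(C)C)c1OC | intermediate (not isolated)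
20 | lithium alkoxide of the 1:1 adduct of 19 with 17, the chromen-6-yl-substituted carbon bearing OLi and N(OMe)Me next to the intact amide (racemic) | [Li]OC(N(C)OC)(C(=O)N(C)OC)c1c(OCOC)c2C=CC(C)(C)Oc2c(CC=C(C)C)c1OC | intermediate (not isolated)
21 | 1-[7-methoxy-5-(methoxymethoxy)-2,2-dimethyl-8-(3-methylbut-2-enyl)-2H-chromen-6-yl]-2-[4-(tetrahydro-2H-pyran-2-yloxy)phenyl]ethane-1,2-dione (racemic at the acetal carbon) | COCOc1c(C(=O)C(=O)c2ccc(OC3CCCCO3)cc2)c(OC)c(CC=C(C)C)c2OC(C)(C)C=Cc12 | intermediate
22 | 1-[5-hydroxy-7-methoxy-2,2-dimethyl-8-(3-methylbut-2-enyl)-2H-chromen-6-yl]-2-(4-hydroxyphenyl)ethane-1,2-dione | COc1c(CC=C(C)C)c2c(c(O)c1C(=O)C(=O)c1ccc(O)cc1)C=CC(C)(C)O2 | target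

**Step count**
Total: 11 steps. Longest linear sequence: 11 steps (1 → 22); compounds 7, 12, 17 and 18 are bought.

**Steps most likely to fail**

Step 5. The stabilised oxocarbenium ion may be captured by the electron-rich ring of a second molecule faster than by the unactivated alkene, or the alkene may oligomerise under the acid. The fallback sets out from 6 and makes the same two pyran bonds in separate events. Excess 2-methylprop-1-enylmagnesium bromide (THF, 0 °C) should add to the aldehyde and form C3–C4, giving racemic 2-(1-hydroxy-3-methylbut-2-enyl)-5-methoxy-3-(triisopropylsilyloxy)phenol F1. Warming this with PPTS in toluene should remove water to give the vinyl ortho-quinone methide 3-methoxy-6-(3-methylbut-2-enylidene)-5-(triisopropylsilyloxy)cyclohexa-2,4-dien-1-one F2, which is not isolated. Its oxa-6π electrocyclisation forms O1–C2 and delivers the chromene directly, so the route is rejoined at 11.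

Step 7. Deprotonation may be incomplete, may stray to C6, or may be followed by migration of silicon from oxygen to the lithiated carbon; the coupling may also occur with allylic transposition. The fallback sets out from the alkene-free chromane 10 and fixes the site with a halogen. NBS (MeCN, −20 °C) should brominate C8, the ring position not shielded by the silyl ether, to give 8-bromo-4,7-dimethoxy-2,2-dimethyl-5-(triisopropylsilyloxy)chromane F3. Bromine–lithium exchange (n-BuLi, THF, −78 °C) gives 4,7-dimethoxy-2,2-dimethyl-5-(triisopropylsilyloxy)chroman-8-yllithium F4, not isolated, which is coupled with 12 under CuBr·SMe2 catalysis to 4,7-dimethoxy-2,2-dimethyl-8-(3-methylbut-2-enyl)-5-(triisopropylsilyloxy)chromane F5. PPTS in hot toluene then eliminates methanol as in step 6, and the route is rejoined at 14.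

Step 10. The base may remove a benzylic-allylic proton of the prenyl group instead of the C6 proton, or the first tetrahedral adduct may collapse so that the Grignard reagent adds twice. The fallback sets out from phenol 15 and builds the diketone without an aryllithium.
- Oxalyl chloride (Et2O, 0 °C, argon stream to expel HCl) should O-acylate the phenol to 7-methoxy-2,2-dimethyl-8-(3-methylbut-2-enyl)-2H-chromen-5-yl chlorooxoacetate F6, not isolated.
- F6 should close by intramolecular Friedel–Crafts acylation at C6, the only free ring position, to the fused benzofuran-2,3-dione with its lactone oxygen on C5 and its keto carbon on C6 of the chromene F7.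
- N,O-dimethylhydroxylamine hydrochloride and pyridine should open the lactone to 2-[5-hydroxy-7-methoxy-2,2-dimethyl-8-(3-methylbut-2-enyl)-2H-chromen-6-yl]-N-methoxy-N-methyl-2-oxoacetamide F8.
- Excess 18 deprotonates the phenol, whose magnesium chelate shields the aryl ketone, and adds to the amide to give 1-[5-hydroxy-7-methoxy-2,2-dimethyl-8-(3-methylbut-2-enyl)-2H-chromen-6-yl]-2-[4-(tetrahydro-2H-pyran-2-yloxy)phenyl]ethane-1,2-dione F9.
- Acid methanolysis of the tetrahydropyranyl ether under the conditions of step 11 then gives the target, so the route is rejoined at 22.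

**Further compounds**
F1 | step 5 | 2-(1-hydroxy-3-methylbut-2-enyl)-5-methoxy-3-(triisopropylsilyloxy)phenol (racemic) | COc1cc(O)c(C(O)C=C(C)C)c(O[Si](C(C)C)(C(C)C)C(C)C)c1
F2 | step 5 | 3-methoxy-6-(3-methylbut-2-enylidene)-5-(triisopropylsilyloxy)cyclohexa-2,4-dien-1-one | COC1=CC(=O)C(=CC=C(C)C)C(O[Si](C(C)C)(C(C)C)C(C)C)=C1
F3 | step 7 | 8-bromo-4,7-dimethoxy-2,2-dimethyl-5-(triisopropylsilyloxy)chromane (racemic) | COC1CC(C)(C)Oc2c(Br)c(OC)cc(O[Si](C(C)C)(C(C)C)C(C)C)c12
F4 | step 7 | 4,7-dimethoxy-2,2-dimethyl-5-(triisopropylsilyloxy)chroman-8-yllithium (racemic) | COC1CC(C)(C)Oc2c([Li])c(OC)cc(O[Si](C(C)C)(C(C)C)C(C)C)c12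
F5 | step 7 | 4,7-dimethoxy-2,2-dimethyl-8-(3-methylbut-2-enyl)-5-(triisopropylsilyloxy)chromane (racemic) | COC1CC(C)(C)Oc2c(CC=C(C)C)c(OC)cc(O[Si](C(C)C)(C(C)C)C(C)C)c12
F6 | step 10 | 7-methoxy-2,2-dimethyl-8-(3-methylbut-2-enyl)-2H-chromen-5-yl chlorooxoacetate | O=C(Cl)C(=O)Oc1cc(OC)c(CC=C(C)C)c2OC(C)(C)C=Cc12
F7 | step 10 | fused benzofuran-2,3-dione of 15, lactone oxygen on C5 and keto carbon on C6 of the chromene | O=C1Oc2c(C1=O)c(OC)c(CC=C(C)C)c1OC(C)(C)C=Cc21
F8 | step 10 | 2-[5-hydroxy-7-methoxy-2,2-dimethyl-8-(3-methylbut-2-enyl)-2H-chromen-6-yl]-N-methoxy-N-methyl-2-oxoacetamide | CON(C)C(=O)C(=O)c1c(O)c2C=CC(C)(C)Oc2c(CC=C(C)C)c1OC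
F9 | step 10 | 1-[5-hydroxy-7-methoxy-2,2-dimethyl-8-(3-methylbut-2-enyl)-2H-chromen-6-yl]-2-[4-(tetrahydro-2H-pyran-2-yloxy)phenyl]ethane-1,2-dione (racemic at the acetal carbon) | COc1c(CC=C(C)C)c2OC(C)(C)C=Cc2c(O)c1C(=O)C(=O)c1ccc(OC2CCCCO2)cc1
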